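the same everywhere: free monomer 39 mM
- south: initiator 0.5 mol%; run made earlier
- north-west: initiator 2 mol%; run made earlier
- flask: initiator 1 mol%; time 15 h

| run | time / h | monomer in chains / % | free monomer / % |
|---|---|---|---|
| south | 2.00 | 1 | 100 |
| south | 4.00 | 1 | 94 |
| south | 6.00 | 3 | 93 |
| south | 8.00 | 2 | 92 |
| south | 10.0 | 6 | 89 |
| south | 12.0 | 6 | 85 |
| north-west | 0.833 | 0 | 99 |
| north-west | 2.50 | 5 | 94 |
| north-west | 4.00 | 6 | 92 |
| north-west | 6.00 | 13 | 88 |
| north-west | 10.0 | 21 | 77 |
| north-west | 12.0 | 25 | 72 |

(each reading ± 1.5 percentage points)

- average number of monomer units in a chain (chains begun, living or dead) at 15 h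
- part of the free monomer that has reacted at 15 h

- the average divides the monomer in chains by the number of chains begun, living and dead together
- the earlier runs were read with a standard deviation of 1.5 percentage points
- the earlier runs do not show the number of chains; that part of a forecast is a guess

Monomer in chains ends higher than it starts in both runs, and its last reading divided by loading and time nearly agrees between them: 1.00 /h in the south run and 1.04 /h in the north-west run. Their mean is g = 1.02 /h, the monomer units entering chains per hour per initiator charged, a reading that carries the scatter. Monomer lost but absent from chains, averaged over the same readings, adds b = 0.00500 /h of the charge. The present reckoning for the flask at 15 h is therefore 15.3% in chains and c = 22.8%. With one chain per initiator charged, dp = g·t = 15.3; fewer chains begun raise it, so this reckoning takes that as a low estimate.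

The forecast gives c 24% (21% to 28%) and dp 20 (11 to 45), saying of dp “This is a guess”.

The flask gives dp 34.6 and c 23.1%, with 15.7% in chains.

    free monomer + initiator → living end + monomer in chains (k = 0.00136 /M/s)
    free monomer + living end → monomer in chains + living end, rate k2*[living end]*[free monomer] (k = 0.0238 /M/s)
    living end + monomer in chains → dead end A (k = 0.00162 /M/s)
    free monomer → uncatalysed product (k = 1.53 × 10⁻⁶ /s)
    initiator → spent initiator B (k = 6.13 × 10⁻⁵ /s)

Initiator in the flask has a half-life of 3.1 h towards spent initiator B, shorter than the 4.1 h towards starting chains at 7.84 h. At 15 h in the flask, 0.289% of the initiator is left and spent initiator B holds 0.212 mM of the 0.390 mM charged, so the initiator efficiency, chains begun per initiator charged, is 45.4%, and g·t divided by it gives 33.7 against the flask's 34.6; in the neighbour flask with 0.4 mol% of initiator, g gives 6.12% in chains at 15 h, where 7.00% stands.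

The earlier runs and the new flask were computed for an exercise, and the scatter is random.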